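**Retrosynthetic overview**

- Target: (2R,4S)-4-(4,5-dimethoxynaphthalen-1-yl)-2-methylchroman-5-ol, 2,4-trans. Chroman locants: O1, C2 (methyl), C4 (naphthyl), C4a, C5 (hydroxyl), C8a; ring A = benzene ring, ring B = pyran ring.
- Both aryl bonds at C4 are cut in one operation: C4–C1' of the naphthalene (Friedel–Crafts arylation of 1,8-dimethoxynaphthalene para to a methoxy group) and C4–C4a (closure of ring B). This leads back to (R)-3-(3-hydroxyphenoxy)butanal, whose aldehyde carbon becomes C4.
- Enabling feature: the C5 hydroxyl of ring A is ortho to C4a and peri to C4, so O5–C5–C4a–C4 is a salicyl alcohol (ortho-quinone methide) array, and C4a is the carbon between O5 and O1. A boron template on O5 steers the tethered aldehyde to C4a; the same O5 then turns C4 into an ortho-quinone methide that captures the naphthalene.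
- C2 (R) comes from ethyl (S)-3-hydroxybutanoate by Mitsunobu inversion with resorcinol; C4 (S) is set trans to the C2 methyl group in the arylation.
- Ring order: ring A (resorcinol) and the naphthalene are bought; ring B is the only ring built and is closed last, together with a temporary boronate ring that is opened again in the same flask.

Key step: step 4

Remark: resorcinol, ethyl (S)-3-hydroxybutanoate and naphthalene-1,8-diol are taken as commercial; the chroman locants defined above are also used for the open-chain precursors.

**Step 1**
Reactants: 1 resorcinol (benzene-1,3-diol); 2 ethyl (S)-3-hydroxybutanoate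
Product: 3 ethyl (R)-3-(3-hydroxyphenoxy)butanoate
Conditions: 1 (4 equiv), PPh3, DIAD, THF, 0 °C to rt
Reagents that add atoms: none
Why: Mitsunobu etherification, in which the phenol of 1 displaces the oxyphosphonium-activated secondary hydroxyl of 2 by SN2 with inversion, so that the S carbinol carbon becomes the R aryl ether carbon (C2 of the target), while the excess of 1 holds back double etherification.

**Step 2**
Reactants: 3 ethyl (R)-3-(3-hydroxyphenoxy)butanoate
Product: 4 (R)-3-(3-hydroxyphenoxy)butanal
Conditions: i-Bu2AlH (2.2 equiv), CH2Cl2, −78 °C; then MeOH, aq. potassium sodium tartrate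
Reagents that add atoms: none
Why: Partial reduction of an ester with i-Bu2AlH, in which the first equivalent is consumed by the phenol and the second gives an aluminium hemiacetal that should be stable at −78 °C and release the aldehyde only on work-up; the stereocenter is not α to the carbonyl group and is not touched.

**Step 3**
Reactants: 5 naphthalene-1,8-diol
Product: 6 1,8-dimethoxynaphthalene
Conditions: NaH (2.5 equiv), MeI (3 equiv), DMF, 0 °C to rt
Reagents that add atoms: iodomethane, CI
Why: Double Williamson O-methylation, with NaH chosen because the second hydroxyl group is held in a strong intramolecular hydrogen bond and needs full deprotonation.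

**Step 4**
Reactants: 4 (R)-3-(3-hydroxyphenoxy)butanal; 6 1,8-dimethoxynaphthalene
Product: 9 cladonaphchrom A, via cyclic phenylboronate 7 (not isolated), via ortho-quinone methide 8 (not isolated)
Conditions: PhB(OH)2 (1.2 equiv), EtCO2H (0.3 equiv), ClCH2CH2Cl (0.01 M, slow addition of 4), reflux, 4 Å molecular sieves; then 6 (3 equiv), BF3·OEt2 (0.3 equiv), −20 °C to 0 °C; aq. NaHCO3
Reagents that add atoms: none
Why: Proposed new method: phenylboronic acid esterifies the C5 hydroxyl of 4 and binds the aldehyde oxygen, and the carbonyl carbon is delivered through a six-membered boron-bridged transition state to the arene carbon ortho to that oxygen, the closest known reaction type being the intermolecular phenylboronic acid-templated ortho-hydroxyalkylation of phenols with aldehydes to 2-phenyl-4H-1,3,2-benzodioxaborins (Nagata reaction), here proposed within one molecule. Ring B closes by 6-exo-trig attack of C4a on the tethered aldehyde carbon (the aromatic C4a–C8a bond lies inside the new ring), and the temporary boronate ring of 7 closes in the same event by B–O condensation. BF3 then ionizes the benzylic C4–O bond of 7 to the boron-bound ortho-quinone methide 8, a cation at C4 stabilized by both ortho oxygens, and 6 adds to it by Friedel–Crafts arylation at its carbon para to a methoxy group, as known for acid-promoted arylation of ortho-hydroxybenzyl alcohols and for electrophilic substitution of 1,8-dimethoxynaphthalene. The C4 stereocenter is set in this arylation under control of the C2 methyl group: pseudo-axial attack on the half-chair of 8 that holds the methyl group pseudo-equatorial should put the naphthyl group trans to it (4S), and the same isomer should be favoured at equilibrium because an in-plane aryl group at C4 would clash with the peri oxygen at C5. The selectivity the step needs is closure at C4a and not at the carbon para to the hydroxyl group, and it is secured because only C4a is both ortho to the boron-bound oxygen and within reach of the three-atom tether, while propionic acid is too weak to drive the untemplated closure and high dilution holds back intermolecular hydroxyalkylation.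

**Compound list**

1 | resorcinol (benzene-1,3-diol) | Oc1cccc(O)c1 | starting material
2 | ethyl (S)-3-hydroxybutanoate | CCOC(=O)C[C@H](C)O | starting material
3 | ethyl (R)-3-(3-hydroxyphenoxy)butanoate | CCOC(=O)C[C@@H](C)Oc1cccc(O)c1 | intermediate
4 | (R)-3-(3-hydroxyphenoxy)butanal | O=CC[C@@H](C)Oc1cccc(O)c1 | intermediate
5 | naphthalene-1,8-diol | Oc1cccc2cccc(O)c12 | starting material
6 | 1,8-dimethoxynaphthalene | COc1cccc2cccc(OC)c12 | intermediate
7 | cyclic phenylboronate bridging O4 and O5 of (2R,4S)-2-methylchromane-4,5-diol (2,4-cis, peri-fused tricycle) | C[C@@H]1C[C@@H]2OB(c3ccccc3)Oc3cccc(O1)c32 | intermediate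
8 | (R)-2-methyl-2,3-dihydro-5H-chromen-5-one (ortho-quinone methide with C4=C4a and C5=O, held in the flask as its oxygen-bound boron complex) | C[C@@H]1CC=C2C(=O)C=CC=C2O1 | intermediate
9 | cladonaphchrom A, (2R,4S)-4-(4,5-dimethoxynaphthalen-1-yl)-2-methylchroman-5-ol | COc1cccc2c([C@@H]3C[C@@H](C)Oc4cccc(O)c43)ccc(OC)c12 | target

Total step count: 4. Longest linear sequence: 3 steps (steps 1, 2 and 4).

**Steps most likely to fail**

1. Step 4 (proposed new method).
   - What may go wrong: intermolecular hydroxyalkylation at the unhindered carbon ortho to the hydroxyl group may outrun the templated closure and give oligomers. β-Elimination of the aryloxy group from the aldehyde at reflux would cost material and erode the C2 configuration. In the second stage the arylation may show poor facial selectivity at C4.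
   - Fallback (known chemistry only), setting out from 2 and coming back at 9: Mitsunobu etherification of 2 with commercial 2-bromoresorcinol (Oc1cccc(O)c1Br, in excess; PPh3, DIAD, THF) should give ethyl (R)-3-(2-bromo-3-hydroxyphenoxy)butanoate F1. Saponification (LiOH, THF/H2O, 0 °C) should give (R)-3-(2-bromo-3-hydroxyphenoxy)butanoic acid F2. Parham cyclization (n-BuLi, 3.2 equiv, THF, −78 °C) should give (R)-5-hydroxy-2-methylchroman-4-one F3; here bromine–lithium exchange fixes the nucleophilic site at the carbon between the two oxygens, and the aryllithium is acylated by the lithium carboxylate of the same molecule. Reduction with NaBH4 in MeOH at 0 °C should give (2R,4S)-2-methylchromane-4,5-diol F4, whose C4 configuration is without consequence. Ionization of F4 with BF3·OEt2 in CH2Cl2 at −20 °C in the presence of 6 passes through the same ortho-quinone methide 8 and should return to 9.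

2. Step 2.
   - What may go wrong: over-reduction to the primary alcohol, stalling of the reduction by a poorly soluble aluminium phenoxide, and β-elimination of the aryloxy group during work-up.
   - Fallback, setting out from 1 and coming back at 4: Mitsunobu etherification of 1 (in excess) with commercial (S)-pent-4-en-2-ol should give, with inversion and without an elimination-prone ester, (R)-3-(pent-4-en-2-yloxy)phenol F5. Lemieux–Johnson cleavage of the terminal alkene (OsO4 cat., NaIO4, 2,6-lutidine, dioxane/H2O, rt) should then reveal the aldehyde 4 under nearly neutral conditions instead of by hydride reduction.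

3. Step 1.
   - What may go wrong: elimination of the activated β-hydroxy ester to ethyl crotonate, and double etherification of resorcinol.
   - Fallback, setting out from 1 and coming back at 3: SN2 ring opening of commercial (S)-4-methyloxetan-2-one at its methyl-bearing carbon by monosodium resorcinolate (1 in excess, NaH, DMF, rt), with alkyl–oxygen cleavage and inversion, should give (R)-3-(3-hydroxyphenoxy)butanoic acid F6. Fischer esterification (EtOH, cat. H2SO4, 50 °C) should give 3.

**Further compounds**

F1 | step 4 | ethyl (R)-3-(2-bromo-3-hydroxyphenoxy)butanoate | CCOC(=O)C[C@@H](C)Oc1cccc(O)c1Br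
F2 | step 4 | (R)-3-(2-bromo-3-hydroxyphenoxy)butanoic acid | OC(=O)C[C@@H](C)Oc1cccc(O)c1Br
F3 | step 4 | (R)-5-hydroxy-2-methylchroman-4-one | C[C@@H]1CC(=O)c2c(O)cccc2O1
F4 | step 4 | (2R,4S)-2-methylchromane-4,5-diol | C[C@@H]1C[C@H](O)c2c(O)cccc2O1
F5 | step 2 | (R)-3-(pent-4-en-2-yloxy)phenol | C=CC[C@@H](C)Oc1cccc(O)c1
F6 | step 1 | (R)-3-(3-hydroxyphenoxy)butanoic acid | OC(=O)C[C@@H](C)Oc1cccc(O)c1
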